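## The problem

Quercetin 3,3'-bissulfate 19 is a flavonol: a phloroglucinol-type ring A fused to a 4-pyranone ring C, with a catechol ring B on C2. It has no stereocentre, so nothing has to be controlled in three dimensions. The difficulty lies in the five oxygens. O3 (the enolic oxygen of ring C) and O3' (ring B) carry hydrogen sulfate esters, while O5, O7 and O4' are free phenols, and O7 and O4' are the most acidic and most readily sulfated positions of the parent pentaol. The pattern therefore cannot come from selective sulfation: O5, O7 and O4' must share one masking group while O3 and O3' are unveiled together. The sulfate monoesters are strong acids, very polar and prone to acid-catalysed S–O cleavage (the enol sulfate at C3 most of all), so they must go in at the penultimate stage and the last step must be neutral. Ring A sets a second task, because its three oxygens end in three different roles (O1 in the ring, O5 and O7), so the symmetry of phloroglucinol must be broken early and cleanly. The feature that opens the key step is C4: a lone carbonyl carbon between C4a of ring A and the oxygen-bearing C3. It can be supplied as carbon monoxide 11, inserted between a ring A aryl iodide and the enolate carbon of a ring B α-alkoxy ketone, after which only the O1–C2 bond of ring C remains to be made.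

## Retrosynthesis

**19 to 18.** The last bonds cut are the three O–CH2Ph bonds of 18, the 5,7,4'-tri-O-benzyl ether of the target. Benzyl is chosen for the oxygens that end free because hydrogenolysis over Pd/C is neutral and leaves aryl and enol sulfates alone; acid-labile or Lewis-acid-labile groups would come off under conditions that hydrolyse the sulfates. The forward step only has to spare the C2=C3 bond of the pyranone and the S–O bonds.

**18 to 17.** Cutting both O–S bonds gives 17, 5,7,4'-tri-O-benzylquercetin, in which O3 and O3' are the only free hydroxyls. Since every free hydroxyl is to be sulfated, the step needs completeness at the hydrogen-bonded O3 and no selectivity. This is why the protecting groups are arranged so that exactly these two oxygens are bare.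

**17 to 14.** Ring C is opened at O1–C2. The three hydroxyls that must be free at this stage (the ring A phenol that becomes O1, O3 and O3') receive one common acid-labile group, methoxymethyl (MOM), which leads to the open-chain 1,3-diketone 14. Cutting C2–C1' (a cross-coupling on a 2-halochromone) or adding O3 late by oxidising a flavone would both be longer. This cut keeps every oxygen in place from the start and makes ring closure a consequence of deprotection: acid frees the ring A phenol, which adds to the ring B ketone, and water is lost. The forward step must leave the benzyl ethers untouched and must close the ring before the diketone can be cleaved.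

**14 to 4, 10 and 11.** The bonds C4a–C4 and C3–C4 are cut together. C4 leaves as carbon monoxide 11, ring A becomes aryl iodide 4, and C2, C3, O3 and ring B stay together in α-(methoxymethoxy) ketone 10. The neighbouring cuts are weaker for this pattern. A Baker–Venkataraman acyl shift or a Friedel–Crafts or Hoesch acylation needs a 2,4,6-trioxygenated ω-alkoxyacetophenone whose oxygens are hard to tell apart. Oxidative cyclisation of a 2'-hydroxychalcone bearing a 6'-substituent tends towards aurones. The carbonylative cut uses two fragments of similar size, each two or three steps from a purchasable compound. The forward reaction must be carbonylative (not direct α-arylation), must acylate at carbon, and must tolerate MOM and benzyl ethers, which its basic conditions do.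

**4 to 2 to 1.** The C–I bond of 4 is cut to MOM ether 2, and the MOM group to 3,5-bis(benzyloxy)phenol 1, a purchasable and already desymmetrised phloroglucinol. The MOM group does two jobs: it later frees O1, and it directs lithiation (through aryllithium 3) to the position between OMOM and OBn. Electrophilic iodination of 2 would not distinguish that position from the one between the two benzyloxy groups.

**10 to 9 to 6 and 7; 6 to 5.** Ketone 10 is traced to alcohol 9 and cut between the future C2 and C3. This gives aldehyde 6 and a hydroxymethyl anion equivalent, (methoxymethoxy)methyllithium 8, generated from stannane 7. Aldehyde 6 comes from 4-(benzyloxy)-3-hydroxybenzaldehyde 5, in which O4' and O3' are already differentiated. Starting instead from an α-halo ketone of the catechol would mean protecting two phenols beside an alkylating side chain and then exchanging halide for oxygen in further steps. The aldehyde route brings the α-oxygen in already protected.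

## Roads not taken

Alternative 1: Ring C is cut at C4–C4a and O1–C2, giving unprotected phloroglucinol A1 and the 2-pivaloyloxy β-keto ester A2, which carries ring B, C2, C3 and C4. Heating the two neat at about 240 °C without catalyst should acylate ring A through a ketene-type species and close ring C in the same operation, giving the 3,3'-dipivalate A3.
- Merits: the key step itself closes the ring, A1 needs no protection and poses no regiochemical question, and no palladium or CO is needed. In these respects it is simpler than the chosen plan.
- Weak points: at 240 °C an enol pivalate and an aryl pivalate sit beside free phenols, so acyl transfer to O5 or O7 can scramble the pattern the step is meant to deliver. Coumarin-type closure of the electron-rich ring A competes. A3 also has the wrong oxygens free, so O7 and O5 would need benzylating and the pivalates removing to reach the equivalent of 17.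
- Comparison: the overall step count is no shorter, and the chosen plan sets an 80 °C key step and a product already carrying the final protecting-group pattern against the operational simplicity of this road.

Alternative 2: Ring C is cut at C3–C4 with reversed polarity. The precursor is the dialdehyde A4, a ring A salicylaldehyde ether of a ring B α-aryloxy acetaldehyde. A thiazolium-derived carbene with an amine base should convert the aromatic formyl group into a Breslow intermediate that adds to the aliphatic formyl group, closing ring C as the 3-hydroxychroman-4-one A5 (mixture of diastereomers).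
- Merits: it is metal-free and mild, and it delivers O3 free while O3' is still masked. The chosen plan does not offer that differentiation, but it is not needed here because both oxygens are sulfated.
- Weak points: the formyl group that must become the acyl anion is flanked by two ortho oxygens and is electron-rich, so it is the slower one to engage the carbene. If the aliphatic aldehyde engages instead, its α-aryloxy group is a leaving group and the molecule fragments by internal redox. A5 is at the dihydroflavonol oxidation level and must be dehydrogenated. A4 needs a long linear sequence in which two aldehydes are handled at different times.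
- Comparison: the chosen plan is more convergent, reaches the flavonol oxidation level directly, and does not depend on which of two carbonyls reacts first.

Alternative 3: Ring A itself is cut. The 4-hydroxy-2-pyranone A6 masks a tetraketide chain; a magnesium alkoxide in its parent alcohol should open it, and the methylene that becomes C4a should attack the ester carbon in a Claisen condensation, closing and aromatising ring A to the 2-alkoxy chalcone-type triol A7.
- Merits: the ring A oxygen pattern arises by construction, without arene substitution chemistry or ring A protecting groups, and the route follows the biosynthetic logic.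
- Weak points: it spends steps building a ring that can be bought. Aldol-type closure and relactonisation compete with the Claisen mode. The enone of A7 is exposed to alkoxide. After the key step ring C is still open and must be closed and dehydrogenated. O5 and O7 emerge free and would have to be protected before sulfation.
- Comparison: the chosen plan starts from a desymmetrised phloroglucinol ether, and after its key step a single acid treatment gives the flavonol with the correct oxygens bare.

Key step: step 6

Remark on the chemistry: sulfate monoesters 18 and 19 are written as neutral hydrogen sulfates, as in the target; in the flask they would be carried as sodium salts, and the acid form is released only by the final cation exchange.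
Remark on the chemistry: 3,5-bis(benzyloxy)phenol 1, 4-(benzyloxy)-3-hydroxybenzaldehyde 5 and tributyl[(methoxymethoxy)methyl]stannane 7 are taken as purchasable.

## Route

Step 1
Reactants: 1 3,5-bis(benzyloxy)phenol
Product: 2 1,3-bis(benzyloxy)-5-(methoxymethoxy)benzene
Conditions: NaH, DMF, 0 °C; MOMCl, 0 °C to rt
Reagents that add atoms: chloromethyl methyl ether, COCCl
Why: Williamson-type O-alkylation of the sodium phenoxide with a hard α-chloro ether; O-alkylation is expected over C-alkylation and the benzyl ethers are inert.

Step 2
Reactants: 2 1,3-bis(benzyloxy)-5-(methoxymethoxy)benzene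
Product: 4 1,5-bis(benzyloxy)-2-iodo-3-(methoxymethoxy)benzene, via aryllithium 3 (not isolated)
Conditions: n-BuLi, THF, 0 °C; I2, THF, −78 °C to rt
Reagents that add atoms: iodine, II
Why: Directed ortho-metalation: the MOM ether chelates lithium and the position between OMOM and OBn is flanked by two oxygens, so deprotonation there should be preferred over the position between the two weaker benzyloxy directors; iodine then traps the aryllithium.

Step 3
Reactants: 5 4-(benzyloxy)-3-hydroxybenzaldehyde
Product: 6 4-(benzyloxy)-3-(methoxymethoxy)benzaldehyde
Conditions: MOMCl, K2CO3, acetone, rt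
Reagents that add atoms: chloromethyl methyl ether, COCCl
Why: Standard MOM protection of a phenol under mild carbonate conditions; the aldehyde is not enolisable and is untouched.

Step 4
Reactants: 6 4-(benzyloxy)-3-(methoxymethoxy)benzaldehyde; 7 tributyl[(methoxymethoxy)methyl]stannane
Product: 9 1-[4-(benzyloxy)-3-(methoxymethoxy)phenyl]-2-(methoxymethoxy)ethan-1-ol (racemic), via (methoxymethoxy)methyllithium 8 (not isolated)
Conditions: 7, n-BuLi, THF, −78 °C; then 6, −78 °C; H2O
Reagents that add atoms: none
Why: Tin–lithium exchange gives the configurationally irrelevant α-alkoxy organolithium, which adds 1,2 to the aryl aldehyde; the new carbinol centre is racemic and is removed by oxidation in step 5.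

Step 5
Reactants: 9 1-[4-(benzyloxy)-3-(methoxymethoxy)phenyl]-2-(methoxymethoxy)ethan-1-ol
Product: 10 1-[4-(benzyloxy)-3-(methoxymethoxy)phenyl]-2-(methoxymethoxy)ethan-1-one
Conditions: DMP, pyridine, CH2Cl2, 0 °C to rt
Reagents that add atoms: none
Why: Dess–Martin oxidation of a secondary benzylic alcohol; the pyridine buffer protects the MOM acetals from the acetic acid released.

Step 6
Reactants: 4 1,5-bis(benzyloxy)-2-iodo-3-(methoxymethoxy)benzene; 10 1-[4-(benzyloxy)-3-(methoxymethoxy)phenyl]-2-(methoxymethoxy)ethan-1-one; 11 carbon monoxide
Product: 14 1-[2,4-bis(benzyloxy)-6-(methoxymethoxy)phenyl]-3-[4-(benzyloxy)-3-(methoxymethoxy)phenyl]-2-(methoxymethoxy)propane-1,3-dione (racemic), via ketone sodium enolate 12 (not isolated), via sodium diketonate 13 (not isolated)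
Conditions: Pd(dba)2 (5 mol %), 1,3-bis(diphenylphosphino)propane (5 mol %), NaN(SiMe3)2 (2.2 equiv), CO (1 atm), THF, 80 °C; aq. NH4Cl
Reagents that add atoms: none
Why: Zerovalent palladium inserts into the C–I bond of 4, CO coordinates and the aryl group migrates to it to give an aroyl complex of divalent palladium, and the enolate 12 of ketone 10 replaces iodide on the metal. Reductive elimination from the carbon-bound enolate forms the C3–C4 bond (the C4a–C4 bond was formed in the insertion) and returns zerovalent palladium; the second equivalent of base stores the product as the stabilised diketonate 13 until the quench. The closest known reaction type is the palladium-catalysed carbonylative α-arylation of aryl alkyl ketones with aryl iodides to give 1,3-diketones. No ring is closed. The one new stereocentre (C2 of the dione, the future C3) is formed racemic and enolisable and needs no control, because it becomes sp2 in step 7. The step needs carbonylative coupling over direct α-arylation: the two ortho alkoxy groups slow direct reductive elimination from the aryl–palladium enolate and speed migration of the electron-rich aryl group to CO, and the CO atmosphere supports this. It also needs C-acylation over O-acylation, which follows because the bond forms by reductive elimination at palladium and not by attack of a free enolate oxygen on an acyl halide. The conditions are basic and non-acidic, so the three MOM and three benzyl ethers should pass unchanged, and 4 has no ortho hydrogen from which an aryne could form.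

Step 7
Reactants: 14 1-[2,4-bis(benzyloxy)-6-(methoxymethoxy)phenyl]-3-[4-(benzyloxy)-3-(methoxymethoxy)phenyl]-2-(methoxymethoxy)propane-1,3-dione
Product: 17 5,7-bis(benzyloxy)-2-[4-(benzyloxy)-3-hydroxyphenyl]-3-hydroxy-4H-chromen-4-one (5,7,4'-tri-O-benzylquercetin), via diphenol diketone 15 (not isolated), via 3-O-MOM flavone 16 (not isolated)
Conditions: 3 M HCl, MeOH–THF, 50 °C
Reagents that add atoms: none
Why: Acid-catalysed acetal exchange should remove the two phenolic MOM groups first; the freed ring A phenol adds to the ring B ketone (6-exo-trig) and the hemiketal dehydrates to the aromatic pyranone (cyclodehydration of a 2'-hydroxy-1,3-diketone), after which the enol-type MOM group on O3 is cleaved; benzyl ethers are stable to these conditions.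

Step 8
Reactants: 17 5,7-bis(benzyloxy)-2-[4-(benzyloxy)-3-hydroxyphenyl]-3-hydroxy-4H-chromen-4-one
Product: 18 5,7-bis(benzyloxy)-2-[4-(benzyloxy)-3-(sulfooxy)phenyl]-4-oxo-4H-chromen-3-yl hydrogen sulfate
Conditions: SO3·pyridine (excess), pyridine, 45 °C; aq. NaHCO3 work-up (carried as the disodium salt)
Reagents that add atoms: sulfur trioxide–pyridine complex, O=S(=O)([O-])[n+]1ccccc1
Why: O-sulfation of a phenol and of an acidic enol with an amine–SO3 complex; both free hydroxyls are to react, so excess reagent and mild heating are used to drive the hydrogen-bonded O3 to completion, and the sodium salt form avoids amine inhibition of the next step.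

Step 9
Reactants: 18 5,7-bis(benzyloxy)-2-[4-(benzyloxy)-3-(sulfooxy)phenyl]-4-oxo-4H-chromen-3-yl hydrogen sulfate
Product: 19 quercetin 3,3'-bis(hydrogen sulfate) (5,7-dihydroxy-2-[4-hydroxy-3-(sulfooxy)phenyl]-4-oxo-4H-chromen-3-yl hydrogen sulfate)
Conditions: H2 (1 atm), 10% Pd/C, MeOH–THF–H2O, rt; cation-exchange resin (H+ form), 0 °C, freeze-drying
Reagents that add atoms: none
Why: Catalytic hydrogenolysis of three aryl benzyl ethers under neutral conditions; sulfate esters and the conjugated C2=C3 bond of the flavone are not expected to be reduced at atmospheric pressure.

## Compound list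

1 | 3,5-bis(benzyloxy)phenol | Oc1cc(OCc2ccccc2)cc(OCc2ccccc2)c1 | starting material
2 | 1,3-bis(benzyloxy)-5-(methoxymethoxy)benzene | COCOc1cc(OCc2ccccc2)cc(OCc2ccccc2)c1 | intermediate
3 | [2,4-bis(benzyloxy)-6-(methoxymethoxy)phenyl]lithium | [Li]c1c(OCOC)cc(OCc2ccccc2)cc1OCc1ccccc1 | intermediate (not isolated)
4 | 1,5-bis(benzyloxy)-2-iodo-3-(methoxymethoxy)benzene | COCOc1cc(OCc2ccccc2)cc(OCc2ccccc2)c1I | intermediate
5 | 4-(benzyloxy)-3-hydroxybenzaldehyde | O=Cc1ccc(OCc2ccccc2)c(O)c1 | starting material
6 | 4-(benzyloxy)-3-(methoxymethoxy)benzaldehyde | COCOc1cc(C=O)ccc1OCc1ccccc1 | intermediate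
7 | tributyl[(methoxymethoxy)methyl]stannane | CCCC[Sn](CCCC)(CCCC)COCOC | starting material
8 | (methoxymethoxy)methyllithium | [Li]COCOC | intermediate (not isolated)
9 | 1-[4-(benzyloxy)-3-(methoxymethoxy)phenyl]-2-(methoxymethoxy)ethan-1-ol (racemic) | COCOCC(O)c1ccc(OCc2ccccc2)c(OCOC)c1 | intermediate
10 | 1-[4-(benzyloxy)-3-(methoxymethoxy)phenyl]-2-(methoxymethoxy)ethan-1-one | COCOCC(=O)c1ccc(OCc2ccccc2)c(OCOC)c1 | intermediate
11 | carbon monoxide | [C-]#[O+] | starting material
12 | sodium (Z)-1-[4-(benzyloxy)-3-(methoxymethoxy)phenyl]-2-(methoxymethoxy)ethen-1-olate | [Na+].[O-]/C(=C\OCOC)c1ccc(OCc2ccccc2)c(OCOC)c1 | intermediate (not isolated)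
13 | sodium enolate of diketone 14 (delocalised; one canonical form drawn) | [Na+].COCOC(C(=O)c1ccc(OCc2ccccc2)c(OCOC)c1)=C([O-])c1c(OCOC)cc(OCc2ccccc2)cc1OCc1ccccc1 | intermediate (not isolated)
14 | 1-[2,4-bis(benzyloxy)-6-(methoxymethoxy)phenyl]-3-[4-(benzyloxy)-3-(methoxymethoxy)phenyl]-2-(methoxymethoxy)propane-1,3-dione (racemic, enolisable) | COCOC(C(=O)c1ccc(OCc2ccccc2)c(OCOC)c1)C(=O)c1c(OCOC)cc(OCc2ccccc2)cc1OCc1ccccc1 | intermediate
15 | 1-[2,4-bis(benzyloxy)-6-hydroxyphenyl]-3-[4-(benzyloxy)-3-hydroxyphenyl]-2-(methoxymethoxy)propane-1,3-dione (racemic) | COCOC(C(=O)c1ccc(OCc2ccccc2)c(O)c1)C(=O)c1c(O)cc(OCc2ccccc2)cc1OCc1ccccc1 | intermediate (not isolated)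
16 | 5,7-bis(benzyloxy)-2-[4-(benzyloxy)-3-hydroxyphenyl]-3-(methoxymethoxy)-4H-chromen-4-one | COCOc1c(-c2ccc(OCc3ccccc3)c(O)c2)oc2cc(OCc3ccccc3)cc(OCc3ccccc3)c2c1=O | intermediate (not isolated)
17 | 5,7-bis(benzyloxy)-2-[4-(benzyloxy)-3-hydroxyphenyl]-3-hydroxy-4H-chromen-4-one | O=c1c(O)c(-c2ccc(OCc3ccccc3)c(O)c2)oc2cc(OCc3ccccc3)cc(OCc3ccccc3)c12 | intermediate
18 | 5,7-bis(benzyloxy)-2-[4-(benzyloxy)-3-(sulfooxy)phenyl]-4-oxo-4H-chromen-3-yl hydrogen sulfate | O=c1c(OS(=O)(=O)O)c(-c2ccc(OCc3ccccc3)c(OS(=O)(=O)O)c2)oc2cc(OCc3ccccc3)cc(OCc3ccccc3)c12 | intermediate
19 | quercetin 3,3'-bis(hydrogen sulfate) | O=c1c(OS(=O)(=O)O)c(-c2ccc(O)c(OS(=O)(=O)O)c2)oc2cc(O)cc(O)c12 | target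

## Step count and risks

Total step count: 9. Longest linear sequence: 7 steps (steps 3, 4, 5, 6, 7, 8 and 9, from aldehyde 5).

**Step 6 (key step).** The most likely failure is stalling at the hindered aroylpalladium stage. The doubly ortho-substituted aroyl complex may accept the bulky α-alkoxy enolate slowly, so that hydrodeiodination of 4 or capture of the acyl group by the amide base competes. The fallback sets out from 2 and 10 and returns at 14. Aryllithium 3, generated from 2 as in step 2, would be quenched with N,N-dimethylformamide instead of iodine to give 2,4-bis(benzyloxy)-6-(methoxymethoxy)benzaldehyde F1. Ketone 10, deprotonated with LiN(i-Pr)2 in THF at −78 °C, would add to F1 in an aldol reaction to give 3-[2,4-bis(benzyloxy)-6-(methoxymethoxy)phenyl]-1-[4-(benzyloxy)-3-(methoxymethoxy)phenyl]-3-hydroxy-2-(methoxymethoxy)propan-1-one F2 as a mixture of diastereomers. Dess–Martin oxidation of F2 would converge on 14. The same two fragments are joined at C3–C4, but C4 comes from a formyl group instead of CO.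

**Step 2.** Deprotonation may stray to a benzylic CH2 (followed by Wittig-type rearrangement) or to the position between the two benzyloxy groups, because benzyl ethers are not fully inert to n-BuLi and are weak directors themselves. The fallback sets out from 1 and returns at 4. Phenol 1 would be iodinated with N-iodosuccinimide in DMF at 0 °C, where two ortho positions compete with one more hindered para position, and 3,5-bis(benzyloxy)-2-iodophenol F3 would be separated from its regioisomer by chromatography. F3 would then be converted into 4 with NaH and chloromethyl methyl ether. The iodine is thus placed by electrophilic substitution before the MOM group is introduced.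

**Step 7.** Methanolysis of the non-enolised, 2-oxygenated 1,3-diketone (retro-Claisen cleavage) may compete with ring closure, because alcohol and acid are present before the ring A phenol is free. The fallback sets out from 14 and returns at 17 by dividing the cascade into two isolated stages. NaHSO4 on silica in CH2Cl2 at room temperature, a reagent that cleaves phenolic MOM ethers and spares alkyl MOM ethers, would free the phenols with no alcohol present, so that 15 closes and dehydrates to the 3-O-MOM flavone 16 (with p-TsOH in toluene if the hemiketal persists). Isolated 16, which no longer contains a cleavable diketone, would then lose its last MOM group in a short HCl–methanol treatment. No compound outside the list arises (entry F0).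

**Step 8.** Sulfation may stay incomplete at the hydrogen-bonded O3, and sulfate may be lost while the very polar bis-sulfate is purified. The fallback sets out from 17 and returns at 18. Compound 17 would be treated with 2,2,2-trichloroethyl chlorosulfate, Et3N and 4-(dimethylamino)pyridine in THF to give the neutral, chromatographable 5,7-bis(benzyloxy)-2-{4-(benzyloxy)-3-[(2,2,2-trichloroethoxy)sulfonyloxy]phenyl}-4-oxo-4H-chromen-3-yl 2,2,2-trichloroethyl sulfate F4. Reductive removal of both trichloroethyl groups with Zn and HCO2NH4 in methanol would deliver 18 as its salt, which is taken into step 9.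

## Further compounds

F1 | step 6 | 2,4-bis(benzyloxy)-6-(methoxymethoxy)benzaldehyde | O=Cc1c(OCOC)cc(OCc2ccccc2)cc1OCc1ccccc1
F2 | step 6 | 3-[2,4-bis(benzyloxy)-6-(methoxymethoxy)phenyl]-1-[4-(benzyloxy)-3-(methoxymethoxy)phenyl]-3-hydroxy-2-(methoxymethoxy)propan-1-one (mixture of racemic diastereomers) | COCOC(C(=O)c1ccc(OCc2ccccc2)c(OCOC)c1)C(O)c1c(OCOC)cc(OCc2ccccc2)cc1OCc1ccccc1
F3 | step 2 | 3,5-bis(benzyloxy)-2-iodophenol | Oc1cc(OCc2ccccc2)cc(OCc2ccccc2)c1I
F0 | step 7 | none | none
F4 | step 8 | 5,7-bis(benzyloxy)-2-{4-(benzyloxy)-3-[(2,2,2-trichloroethoxy)sulfonyloxy]phenyl}-4-oxo-4H-chromen-3-yl 2,2,2-trichloroethyl sulfate | O=c1c(OS(=O)(=O)OCC(Cl)(Cl)Cl)c(-c2ccc(OCc3ccccc3)c(OS(=O)(=O)OCC(Cl)(Cl)Cl)c2)oc2cc(OCc3ccccc3)cc(OCc3ccccc3)c12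
A1 | alternative 1 | phloroglucinol | Oc1cc(O)cc(O)c1
A2 | alternative 1 | ethyl 3-[4-(benzyloxy)-3-(pivaloyloxy)phenyl]-3-oxo-2-(pivaloyloxy)propanoate (racemic) | CCOC(=O)C(OC(=O)C(C)(C)C)C(=O)c1ccc(OCc2ccccc2)c(OC(=O)C(C)(C)C)c1
A3 | alternative 1 | 4'-O-benzyl-3,3'-di-O-pivaloylquercetin | O=c1c(OC(=O)C(C)(C)C)c(-c2ccc(OCc3ccccc3)c(OC(=O)C(C)(C)C)c2)oc2cc(O)cc(O)c12
A4 | alternative 2 | 2-[3,5-bis(benzyloxy)-2-formylphenoxy]-2-[4-(benzyloxy)-3-(methoxymethoxy)phenyl]acetaldehyde (racemic) | O=CC(Oc1cc(OCc2ccccc2)cc(OCc2ccccc2)c1C=O)c1ccc(OCc2ccccc2)c(OCOC)c1
A5 | alternative 2 | 5,7-bis(benzyloxy)-2-[4-(benzyloxy)-3-(methoxymethoxy)phenyl]-3-hydroxychroman-4-one (mixture of diastereomers) | O=C1c2c(OCc3ccccc3)cc(OCc3ccccc3)cc2OC(c2ccc(OCc3ccccc3)c(OCOC)c2)C1O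
A6 | alternative 3 | 6-{(3Z)-4-[4-(benzyloxy)-3-(methoxymethoxy)phenyl]-3-(methoxymethoxy)-2-oxobut-3-en-1-yl}-4-hydroxy-2H-pyran-2-one | O=c1cc(O)cc(CC(=O)/C(OCOC)=C/c2ccc(OCc3ccccc3)c(OCOC)c2)o1
A7 | alternative 3 | (Z)-3-[4-(benzyloxy)-3-(methoxymethoxy)phenyl]-2-(methoxymethoxy)-1-(2,4,6-trihydroxyphenyl)prop-2-en-1-one | O=C(c1c(O)cc(O)cc1O)/C(OCOC)=C/c1ccc(OCc2ccccc2)c(OCOC)c1
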